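**Retrosynthetic overview**
- The acetate comes from the threo benzylic alcohol, which is carried through the route as its TBS ether.
- The C9 methyl group comes from CH2OTs, and that from CH2OH, obtained by reductive removal of an N-acyl oxazolidinone.
- Key disconnection C7–C8: Evans syn boron aldol between an (R)-N-(aryloxyacetyl)oxazolidinone and veratraldehyde, which sets both stereocentres in one step.
- The aldol donor comes from methoxyeugenol, ethyl bromoacetate and (R)-4-benzyl-2-oxazolidinone, so the aryl ether C8–O bond is made first.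
- No ring is formed: both benzene rings are bought (methoxyeugenol and veratraldehyde).

Assumption: the target is the (7S,8S)-threo acetate exactly as drawn (C7 = benzylic acetoxy carbon, C8 = aryloxy carbon, C9 = methyl carbon).

**Route**

Step 1
Reactants: 1 4-allyl-2,6-dimethoxyphenol (methoxyeugenol); 2 ethyl bromoacetate
Product: 3 ethyl 2-(4-allyl-2,6-dimethoxyphenoxy)acetate
Conditions: K2CO3, acetone, reflux
Reagents that add atoms: none
Why: Williamson ether synthesis, in which the phenoxide formed by K2CO3 displaces bromide from the highly SN2-reactive α-bromo ester while the mild base leaves the allyl group unisomerised.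

Step 2
Reactants: 3 ethyl 2-(4-allyl-2,6-dimethoxyphenoxy)acetate
Product: 4 2-(4-allyl-2,6-dimethoxyphenoxy)acetic acid
Conditions: LiOH·H2O, THF/H2O, rt; then 1 M HCl
Reagents that add atoms: lithium hydroxide, [Li+].[OH-]
Why: Saponification of an unhindered ethyl ester is fast at room temperature and touches neither the aryl ether nor the allyl group.

Step 3
Reactants: 4 2-(4-allyl-2,6-dimethoxyphenoxy)acetic acid; 5 (R)-4-benzyl-2-oxazolidinone
Product: 7 (R)-4-benzyl-3-[2-(4-allyl-2,6-dimethoxyphenoxy)acetyl]oxazolidin-2-one, via mixed pivalic anhydride 6 (not isolated)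
Conditions: PivCl, Et3N, THF, −20 °C; then LiCl, 5, −20 °C → rt
Reagents that add atoms: none
Why: N-acylation of the Evans auxiliary by the mixed-anhydride method, in which the tert-butyl group shields the pivaloyl carbonyl of 6 so that the LiCl-activated oxazolidinone attacks only the aryloxyacetyl carbonyl; no stereocentre is formed and the auxiliary centre is untouched.

Step 4
Reactants: 7 (R)-4-benzyl-3-[2-(4-allyl-2,6-dimethoxyphenoxy)acetyl]oxazolidin-2-one; 8 3,4-dimethoxybenzaldehyde (veratraldehyde)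
Product: 11 (R)-4-benzyl-3-[(2R,3S)-2-(4-allyl-2,6-dimethoxyphenoxy)-3-(3,4-dimethoxyphenyl)-3-hydroxypropanoyl]oxazolidin-2-one, via Z-dibutylboron enolate 9 (not isolated), via dibutylboron aldolate 10 (not isolated)
Conditions: n-Bu2BOTf, Et3N, CH2Cl2, −78 → 0 °C; 8, −78 → 0 °C; then pH 7 buffer (NaH2PO4/Na2HPO4), MeOH, 30% H2O2, 0 °C
Reagents that add atoms: none
Why: Evans syn glycolate aldol, in which soft enolisation gives the Z-boron enolate 9 that reacts through a closed Zimmerman–Traxler chair with the auxiliary carbonyl turned away from the enolate oxygen, so the aldehyde adds to the face opposite the benzyl group and sets C8 (2R in the imide) and C7 (3S) together as the syn pair, which is the threo (7S,8S) relationship of the target.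

Step 5
Reactants: 11 (R)-4-benzyl-3-[(2R,3S)-2-(4-allyl-2,6-dimethoxyphenoxy)-3-(3,4-dimethoxyphenyl)-3-hydroxypropanoyl]oxazolidin-2-one
Product: 12 (R)-4-benzyl-3-[(2R,3S)-2-(4-allyl-2,6-dimethoxyphenoxy)-3-(tert-butyldimethylsilyloxy)-3-(3,4-dimethoxyphenyl)propanoyl]oxazolidin-2-one
Conditions: TBSOTf, 2,6-lutidine, CH2Cl2, 0 °C
Reagents that add atoms: tert-butyldimethylsilyl trifluoromethanesulfonate, CC(C)(C)[Si](C)(C)OS(=O)(=O)C(F)(F)F
Why: Silyl ether formation with the strongly electrophilic TBSOTf and the hindered base 2,6-lutidine caps the benzylic hydroxyl without retro-aldol or epimerisation, so the later sulfonylation and hydride steps meet only one alcohol.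

Step 6
Reactants: 12 (R)-4-benzyl-3-[(2R,3S)-2-(4-allyl-2,6-dimethoxyphenoxy)-3-(tert-butyldimethylsilyloxy)-3-(3,4-dimethoxyphenyl)propanoyl]oxazolidin-2-one
Product: 13 (2S,3S)-2-(4-allyl-2,6-dimethoxyphenoxy)-3-(tert-butyldimethylsilyloxy)-3-(3,4-dimethoxyphenyl)propan-1-ol
Conditions: LiBH4, MeOH, THF, 0 °C
Reagents that add atoms: none
Why: Reductive removal of the Evans auxiliary, in which LiBH4/MeOH attacks the more electrophilic exocyclic imide carbonyl and reduces it to the primary alcohol with release of recoverable 5, while the silyl ether blocks retro-aldol and both stereocentres are untouched (the C8 descriptor changes only because the CIP ranking changes).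

Step 7
Reactants: 13 (2S,3S)-2-(4-allyl-2,6-dimethoxyphenoxy)-3-(tert-butyldimethylsilyloxy)-3-(3,4-dimethoxyphenyl)propan-1-ol
Product: 14 (2S,3S)-2-(4-allyl-2,6-dimethoxyphenoxy)-3-(tert-butyldimethylsilyloxy)-3-(3,4-dimethoxyphenyl)propyl 4-methylbenzenesulfonate
Conditions: TsCl, Et3N, 4-(dimethylamino)pyridine (cat.), CH2Cl2, 0 °C → rt
Reagents that add atoms: p-toluenesulfonyl chloride, Cc1ccc(cc1)S(Cl)(=O)=O
Why: Sulfonylation of the only free hydroxyl under nucleophilic catalysis turns the primary C9–OH into a leaving group without touching the stereocentres.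

Step 8
Reactants: 14 (2S,3S)-2-(4-allyl-2,6-dimethoxyphenoxy)-3-(tert-butyldimethylsilyloxy)-3-(3,4-dimethoxyphenyl)propyl 4-methylbenzenesulfonate
Product: 15 tert-butyl{[(1S,2S)-2-(4-allyl-2,6-dimethoxyphenoxy)-1-(3,4-dimethoxyphenyl)propyl]oxy}dimethylsilane
Conditions: LiBHEt3, THF, 0 °C → rt
Reagents that add atoms: none
Why: SN2 hydride displacement of a primary tosylate by LiBHEt3 converts CH2OTs into the C9 methyl group at a non-stereogenic carbon, so C7 and C8 are retained and the isolated terminal alkene and the silyl ether are inert.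

Step 9
Reactants: 15 tert-butyl{[(1S,2S)-2-(4-allyl-2,6-dimethoxyphenoxy)-1-(3,4-dimethoxyphenyl)propyl]oxy}dimethylsilane
Product: 16 (1S,2S)-2-(4-allyl-2,6-dimethoxyphenoxy)-1-(3,4-dimethoxyphenyl)propan-1-ol
Conditions: Bu4NF, THF, 0 °C → rt
Reagents that add atoms: none
Why: Fluoride-mediated desilylation driven by the strong Si–F bond frees the benzylic alcohol under non-acidic conditions, which avoids ionisation of the electron-rich benzylic C7–O bond and so keeps its configuration.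

Step 10
Reactants: 16 (1S,2S)-2-(4-allyl-2,6-dimethoxyphenoxy)-1-(3,4-dimethoxyphenyl)propan-1-ol
Product: 17 (1S,2S)-2-(4-allyl-2,6-dimethoxyphenoxy)-1-(3,4-dimethoxyphenyl)propyl acetate (CNP0290230.2)
Conditions: Ac2O, pyridine, 4-(dimethylamino)pyridine (cat.), CH2Cl2, rt
Reagents that add atoms: acetic anhydride, CC(=O)OC(C)=O
Why: Nucleophile-catalysed O-acylation (acyl transfer through the N-acetylpyridinium ion) esterifies the secondary benzylic alcohol at oxygen with retention at C7 and gives the target.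

**Compound list**

1 | 4-allyl-2,6-dimethoxyphenol (methoxyeugenol) | C=CCc1cc(OC)c(O)c(OC)c1 | starting material
2 | ethyl bromoacetate | CCOC(=O)CBr | starting material
3 | ethyl 2-(4-allyl-2,6-dimethoxyphenoxy)acetate | C=CCc1cc(OC)c(OCC(=O)OCC)c(OC)c1 | intermediate
4 | 2-(4-allyl-2,6-dimethoxyphenoxy)acetic acid | C=CCc1cc(OC)c(OCC(=O)O)c(OC)c1 | intermediate
5 | (R)-4-benzyl-2-oxazolidinone | O=C1N[C@H](Cc2ccccc2)CO1 | starting material
6 | 2-(4-allyl-2,6-dimethoxyphenoxy)acetic pivalic anhydride (mixed anhydride, not isolated) | C=CCc1cc(OC)c(OCC(=O)OC(=O)C(C)(C)C)c(OC)c1 | intermediate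
7 | (R)-4-benzyl-3-[2-(4-allyl-2,6-dimethoxyphenoxy)acetyl]oxazolidin-2-one | C=CCc1cc(OC)c(OCC(=O)N2[C@H](Cc3ccccc3)COC2=O)c(OC)c1 | intermediate
8 | 3,4-dimethoxybenzaldehyde (veratraldehyde) | COc1ccc(C=O)cc1OC | starting material
9 | Z-dibutylboron enolate of 7 (not isolated) | CCCCB(CCCC)O/C(=C\Oc1c(OC)cc(CC=C)cc1OC)N1[C@H](Cc2ccccc2)COC1=O | intermediate
10 | O-dibutylboryl aldolate of 11 (not isolated) | C=CCc1cc(OC)c(O[C@@H](C(=O)N3[C@H](Cc4ccccc4)COC3=O)[C@@H](OB(CCCC)CCCC)c2ccc(OC)c(OC)c2)c(OC)c1 | intermediate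
11 | (R)-4-benzyl-3-[(2R,3S)-2-(4-allyl-2,6-dimethoxyphenoxy)-3-(3,4-dimethoxyphenyl)-3-hydroxypropanoyl]oxazolidin-2-one | C=CCc1cc(OC)c(O[C@@H](C(=O)N3[C@H](Cc4ccccc4)COC3=O)[C@@H](O)c2ccc(OC)c(OC)c2)c(OC)c1 | intermediate
12 | (R)-4-benzyl-3-[(2R,3S)-2-(4-allyl-2,6-dimethoxyphenoxy)-3-(tert-butyldimethylsilyloxy)-3-(3,4-dimethoxyphenyl)propanoyl]oxazolidin-2-one | C=CCc1cc(OC)c(O[C@@H](C(=O)N3[C@H](Cc4ccccc4)COC3=O)[C@@H](O[Si](C)(C)C(C)(C)C)c2ccc(OC)c(OC)c2)c(OC)c1 | intermediate
13 | (2S,3S)-2-(4-allyl-2,6-dimethoxyphenoxy)-3-(tert-butyldimethylsilyloxy)-3-(3,4-dimethoxyphenyl)propan-1-ol | C=CCc1cc(OC)c(O[C@@H](CO)[C@@H](O[Si](C)(C)C(C)(C)C)c2ccc(OC)c(OC)c2)c(OC)c1 | intermediate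
14 | (2S,3S)-2-(4-allyl-2,6-dimethoxyphenoxy)-3-(tert-butyldimethylsilyloxy)-3-(3,4-dimethoxyphenyl)propyl 4-methylbenzenesulfonate | C=CCc1cc(OC)c(O[C@@H](COS(=O)(=O)c3ccc(C)cc3)[C@@H](O[Si](C)(C)C(C)(C)C)c2ccc(OC)c(OC)c2)c(OC)c1 | intermediate
15 | tert-butyl{[(1S,2S)-2-(4-allyl-2,6-dimethoxyphenoxy)-1-(3,4-dimethoxyphenyl)propyl]oxy}dimethylsilane | C=CCc1cc(OC)c(O[C@@H](C)[C@@H](O[Si](C)(C)C(C)(C)C)c2ccc(OC)c(OC)c2)c(OC)c1 | intermediate
16 | (1S,2S)-2-(4-allyl-2,6-dimethoxyphenoxy)-1-(3,4-dimethoxyphenyl)propan-1-ol | C=CCc1cc(OC)c(O[C@@H](C)[C@@H](O)c2ccc(OC)c(OC)c2)c(OC)c1 | intermediate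
17 | (1S,2S)-2-(4-allyl-2,6-dimethoxyphenoxy)-1-(3,4-dimethoxyphenyl)propyl acetate | C=CCc1cc(OC)c(O[C@@H](C)[C@@H](OC(C)=O)c2ccc(OC)c(OC)c2)c(OC)c1 | target

**Step count and risks**

Total step count: 10. Longest linear sequence: 10 steps (1 → 17); the other bought pieces 2, 5 and 8 enter at steps 1, 3 and 4.

Steps most likely to fail:

Step 4 (boron aldol). The hindered 2,6-dimethoxyphenoxy group may slow enolisation, and the electron-rich aldehyde may erode conversion or syn selectivity. The fallback sets out from acid 4 and comes back at alcohol 13. Acid 4 is coupled with commercial (R)-4-benzyl-1,3-thiazolidine-2-thione (EDC·HCl, 4-(dimethylamino)pyridine, CH2Cl2) to give (R)-3-[2-(4-allyl-2,6-dimethoxyphenoxy)acetyl]-4-benzyl-1,3-thiazolidine-2-thione F1. Its chlorotitanium enolate (TiCl4 1.05 equiv, i-Pr2NEt 1.1 equiv, N-methyl-2-pyrrolidone 1.0 equiv, CH2Cl2, −78 → 0 °C) adds to 8 in the same facial sense as the boron aldol. This gives the syn adduct (R)-4-benzyl-3-[(2R,3S)-2-(4-allyl-2,6-dimethoxyphenoxy)-3-(3,4-dimethoxyphenyl)-3-hydroxypropanoyl]-1,3-thiazolidine-2-thione F2, whose yellow colour helps chromatographic removal of minor isomers. Silylation (TBSOTf, 2,6-lutidine) gives the TBS ether (R)-4-benzyl-3-[(2R,3S)-2-(4-allyl-2,6-dimethoxyphenoxy)-3-(tert-butyldimethylsilyloxy)-3-(3,4-dimethoxyphenyl)propanoyl]-1,3-thiazolidine-2-thione F3. The very labile thione auxiliary is then removed with NaBH4 in THF/EtOH at 0 °C to give 13.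

Step 6 (reductive auxiliary removal). With the bulky β-silyloxy group, hydride may attack the ring carbonyl of the oxazolidinone, or borane formed in the flask may hydroborate the allyl group. The fallback sets out from 12 and comes back at 13. Imide 12 is transesterified with MeOMgBr (from MeMgBr and MeOH, CH2Cl2/MeOH, 0 °C) to methyl (2R,3S)-2-(4-allyl-2,6-dimethoxyphenoxy)-3-(tert-butyldimethylsilyloxy)-3-(3,4-dimethoxyphenyl)propanoate F4. This ester is reduced with i-Bu2AlH (CH2Cl2, −78 → 0 °C) to 13.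

Step 8 (hydride displacement). The tosylate sits on a β-branched, β-oxygenated carbon, so LiBHEt3 may attack sulfur and return 13, or the reaction may stall. The fallback sets out from 14 and comes back at 15. Finkelstein exchange (NaI, 2-butanone, reflux) gives tert-butyl{[(1S,2R)-2-(4-allyl-2,6-dimethoxyphenoxy)-1-(3,4-dimethoxyphenyl)-3-iodopropyl]oxy}dimethylsilane F5. The iodide is reduced in a radical chain (Bu3SnH in excess, azobisisobutyronitrile, toluene, 80 °C) to 15. The stannane concentration is kept high so that hydrogen transfer outruns β-scission of the aryloxy group.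

**Further compounds**

F1 | step 4 | (R)-3-[2-(4-allyl-2,6-dimethoxyphenoxy)acetyl]-4-benzyl-1,3-thiazolidine-2-thione | C=CCc1cc(OC)c(OCC(=O)N2[C@H](Cc3ccccc3)CSC2=S)c(OC)c1
F2 | step 4 | (R)-4-benzyl-3-[(2R,3S)-2-(4-allyl-2,6-dimethoxyphenoxy)-3-(3,4-dimethoxyphenyl)-3-hydroxypropanoyl]-1,3-thiazolidine-2-thione | C=CCc1cc(OC)c(O[C@@H](C(=O)N3[C@H](Cc4ccccc4)CSC3=S)[C@@H](O)c2ccc(OC)c(OC)c2)c(OC)c1
F3 | step 4 | (R)-4-benzyl-3-[(2R,3S)-2-(4-allyl-2,6-dimethoxyphenoxy)-3-(tert-butyldimethylsilyloxy)-3-(3,4-dimethoxyphenyl)propanoyl]-1,3-thiazolidine-2-thione | C=CCc1cc(OC)c(O[C@@H](C(=O)N3[C@H](Cc4ccccc4)CSC3=S)[C@@H](O[Si](C)(C)C(C)(C)C)c2ccc(OC)c(OC)c2)c(OC)c1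
F4 | step 6 | methyl (2R,3S)-2-(4-allyl-2,6-dimethoxyphenoxy)-3-(tert-butyldimethylsilyloxy)-3-(3,4-dimethoxyphenyl)propanoate | C=CCc1cc(OC)c(O[C@@H](C(=O)OC)[C@@H](O[Si](C)(C)C(C)(C)C)c2ccc(OC)c(OC)c2)c(OC)c1
F5 | step 8 | tert-butyl{[(1S,2R)-2-(4-allyl-2,6-dimethoxyphenoxy)-1-(3,4-dimethoxyphenyl)-3-iodopropyl]oxy}dimethylsilane | C=CCc1cc(OC)c(O[C@@H](CI)[C@@H](O[Si](C)(C)C(C)(C)C)c2ccc(OC)c(OC)c2)c(OC)c1
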